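**Strategy.** The 19-membered lactam ring (N, C1–C15, arene C16, C21 and C20) is disconnected at C4–C5, the site of the ring Z-alkene of the C2–C5 dienamide. One ring-closing alkyne metathesis joins the C2–C4 enyne of an anilide to the C5 alkyne beside the C6 methoxy group (both capped with methyl); it closes the macrocycle and installs a C4≡C5 bond that syn hydrogenation later turns into the Z-alkene. The precursor is an open-chain 2,5-dimethoxyanilide that already holds all seven stereocentres, the E-C8 alkene, a C11/C12 acetonide and a C7 silyl ether; the hydroquinone is released at the end through the quinone.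

Key step: step 23

Remark (numbering): locants C1–C21 are those of the target ring: C1 amide carbonyl, C2–C15 the chain to the benzylic carbon, C16–C21 the arene (C16 bears C15, C18 and C21 bear oxygen, C20 bears nitrogen).
Remark (assumption): compounds 1, 15, 24 and 25 are taken as commercial; the (Z)-crotylborane of steps 2 and 9 is prepared beforehand from (Z)-but-2-ene, n-BuLi/KOtBu, (+)-Ipc2BOMe (from (−)-α-pinene) and BF3·OEt2 and is added as a solution.
Remark (structures): compounds 30 and 31 carry the target configuration at all seven stereocentres (6S,7S,10S,11R,12S,14S,15R) and the E-C2 and E-C8 alkenes. The C5–C7 unit is built by a glycolate aldol, so that no ozonolysis is needed once the C8 alkene is in place.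

Step 1
Reactants: 1 2-hydroxy-5-methoxy-3-nitrobenzaldehyde
Product: 2 2,5-dimethoxy-3-nitrobenzaldehyde
Conditions: MeI, K2CO3, DMF, 50 °C
Reagents that add atoms: iodomethane, CI
Why: Williamson etherification, in which the acidic phenol flanked by formyl and nitro groups is deprotonated by K2CO3 and the phenoxide is methylated by SN2 attack on iodomethane.

Step 2
Reactants: 2 2,5-dimethoxy-3-nitrobenzaldehyde
Product: 3 (1R,2S)-1-(2,5-dimethoxy-3-nitrophenyl)-2-methylbut-3-en-1-ol
Conditions: (Z)-crotyl-B(Ipc)2 [from (+)-Ipc2BOMe], THF/Et2O, −78 °C; then NaOH, H2O2, 0 °C to rt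
Reagents that add atoms: B-[(Z)-but-2-enyl]diisopinocampheylborane, C/C=C\CB([C@H]1C[C@H]2C[C@@H]([C@@H]1C)C2(C)C)[C@H]1C[C@H]2C[C@@H]([C@@H]1C)C2(C)C
Why: Brown asymmetric crotylboration through a chair Zimmerman–Traxler transition state, in which the Z geometry of the crotyl group should give the 14,15-syn pair and the isopinocampheyl groups derived from (−)-α-pinene should direct addition to the Re face of the aldehyde, setting C15 as R and C14 as S.

Step 3
Reactants: 3 (1R,2S)-1-(2,5-dimethoxy-3-nitrophenyl)-2-methylbut-3-en-1-ol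
Product: 4 2,5-dimethoxy-1-[(1R,2S)-1-methoxy-2-methylbut-3-en-1-yl]-3-nitrobenzene
Conditions: Me3OBF4, 1,8-bis(dimethylamino)naphthalene, CH2Cl2, rt
Reagents that add atoms: trimethyloxonium tetrafluoroborate, C[O+](C)C.F[B-](F)(F)F
Why: O-methylation of the secondary benzylic alcohol with Meerwein's salt under non-nucleophilic buffering, which avoids an alkoxide next to the nitro-activated aryl ether and touches no stereocentre.

Step 4
Reactants: 4 2,5-dimethoxy-1-[(1R,2S)-1-methoxy-2-methylbut-3-en-1-yl]-3-nitrobenzene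
Product: 5 (4S,5R)-5-(2,5-dimethoxy-3-nitrophenyl)-5-methoxy-4-methylpentanal
Conditions: Rh(acac)(CO)2 (1 mol%), Xantphos [4,5-bis(diphenylphosphino)-9,9-dimethylxanthene] (2 mol%), CO/H2 (1:1, 10 bar), toluene, 70 °C
Reagents that add atoms: carbon monoxide, [C-]#[O+]
Why: Rhodium-catalysed hydroformylation with a wide-bite-angle diphosphine should place the formyl group on the terminal carbon of the allylically branched monosubstituted alkene, adding C11 without touching C14 or C15.

Step 5
Reactants: 5 (4S,5R)-5-(2,5-dimethoxy-3-nitrophenyl)-5-methoxy-4-methylpentanal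
Product: 7 (2S,4S,5R)-2-(anilinooxy)-5-(2,5-dimethoxy-3-nitrophenyl)-5-methoxy-4-methylpentan-1-ol, via anilinooxy aldehyde 6 (not isolated)
Conditions: D-proline (20 mol%), PhNO, DMSO, rt; then NaBH4, EtOH, 0 °C
Reagents that add atoms: nitrosobenzene, O=Nc1ccccc1
Why: Proline-catalysed α-aminoxylation, in which the enamine of 5 attacks the oxygen of nitrosobenzene held by the carboxylic acid of D-proline, so that C12 should be set as S under catalyst control before NaBH4 reduces the labile aldehyde in the same flask.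

Step 6
Reactants: 7 (2S,4S,5R)-2-(anilinooxy)-5-(2,5-dimethoxy-3-nitrophenyl)-5-methoxy-4-methylpentan-1-ol
Product: 8 (2S,4S,5R)-5-(2,5-dimethoxy-3-nitrophenyl)-5-methoxy-4-methylpentane-1,2-diol
Conditions: CuSO4·5H2O (30 mol%), MeOH, 0 °C to rt
Reagents that add atoms: none
Why: Copper-sulfate-catalysed N–O bond cleavage of the O-alkyl-N-arylhydroxylamine should free the secondary alcohol without the dissolving metal or hydrogen that would also reduce the nitroarene.

Step 7
Reactants: 8 (2S,4S,5R)-5-(2,5-dimethoxy-3-nitrophenyl)-5-methoxy-4-methylpentane-1,2-diol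
Product: 9 bis(triethylsilyl) ether of diol 8
Conditions: Et3SiCl, imidazole, DMF, 0 °C to rt
Reagents that add atoms: chlorotriethylsilane, CC[Si](CC)(CC)Cl
Why: Imidazole-promoted silylation of both hydroxyl groups, chosen because the primary triethylsilyl ether can be oxidized away selectively in the next step.

Step 8
Reactants: 9 bis(triethylsilyl) ether of diol 8
Product: 10 (2S,4S,5R)-5-(2,5-dimethoxy-3-nitrophenyl)-5-methoxy-4-methyl-2-(triethylsilyloxy)pentanal
Conditions: (COCl)2, DMSO, CH2Cl2, −78 to −40 °C; Et3N, −78 °C to rt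
Reagents that add atoms: none
Why: Swern oxidation, whose chlorosulfonium reagent should cleave only the less hindered primary triethylsilyl ether and oxidize the resulting alkoxysulfonium salt to the aldehyde, leaving the C12 silyl ether in place.

Step 9
Reactants: 10 (2S,4S,5R)-5-(2,5-dimethoxy-3-nitrophenyl)-5-methoxy-4-methyl-2-(triethylsilyloxy)pentanal
Product: 11 (3S,4R,5S,7S,8R)-8-(2,5-dimethoxy-3-nitrophenyl)-8-methoxy-3,7-dimethyl-5-(triethylsilyloxy)oct-1-en-4-ol
Conditions: (Z)-crotyl-B(Ipc)2 [from (+)-Ipc2BOMe], THF/Et2O, −78 °C; then NaOH, H2O2, 0 °C to rt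
Reagents that add atoms: B-[(Z)-but-2-enyl]diisopinocampheylborane, C/C=C\CB([C@H]1C[C@H]2C[C@@H]([C@@H]1C)C2(C)C)[C@H]1C[C@H]2C[C@@H]([C@@H]1C)C2(C)C
Why: Brown (Z)-crotylboration as in step 2, in which the Re face favoured by the reagent is also the Felkin–Anh face anti to the C12 silyloxy group, so that matched double stereocontrol should give 10,11-syn and 11,12-anti (C10 S, C11 R).

Step 10
Reactants: 11 (3S,4R,5S,7S,8R)-8-(2,5-dimethoxy-3-nitrophenyl)-8-methoxy-3,7-dimethyl-5-(triethylsilyloxy)oct-1-en-4-ol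
Product: 13 (4R,5S)-4-[(2S)-but-3-en-2-yl]-5-[(2S,3R)-3-(2,5-dimethoxy-3-nitrophenyl)-3-methoxy-2-methylpropyl]-2,2-dimethyl-1,3-dioxolane, via free diol 12 (not isolated)
Conditions: camphorsulfonic acid (cat.), MeOH, 0 °C; evaporate; 2,2-dimethoxypropane, acetone, rt
Reagents that add atoms: 2,2-dimethoxypropane, COC(C)(C)OC
Why: Acid-catalysed methanolysis of the silyl ether followed by transacetalization should close the cis-dioxolane of the anti-diol, and a silyl shift between O11 and O12 in step 9 would be without consequence.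

Step 11
Reactants: 13 acetonide alkene (C9 vinyl)
Product: 14 (2E,4S)-4-{(4R,5S)-5-[(2S,3R)-3-(2,5-dimethoxy-3-nitrophenyl)-3-methoxy-2-methylpropyl]-2,2-dimethyl-1,3-dioxolan-4-yl}-2-methylpent-2-enal
Conditions: methacrolein (10 equiv), RuCl2(=CH-C6H4-2-OiPr)(H2IMes) (second-generation Hoveyda–Grubbs catalyst, 5 mol%), CH2Cl2, 40 °C
Reagents that add atoms: methacrolein, CC(=C)C=O
Why: Olefin cross-metathesis of the terminal alkene with an excess of the electron-poor 1,1-disubstituted partner should give the trisubstituted enal with the thermodynamically preferred E geometry (C10 trans to the formyl group).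

Step 12
Reactants: 15 (R)-4-benzyloxazolidin-2-one
Product: 16 (R)-4-benzyl-3-(2-methoxyacetyl)oxazolidin-2-one
Conditions: n-BuLi, THF, −78 °C; MeOCH2COCl, −78 to 0 °C
Reagents that add atoms: methoxyacetyl chloride, COCC(=O)Cl
Why: N-acylation of the lithiated oxazolidinone with the acid chloride, the standard entry to Evans glycolate imides.

Step 13
Reactants: 14 enal (C7 aldehyde); 16 (R)-4-benzyl-3-(2-methoxyacetyl)oxazolidin-2-one
Product: 17 syn-aldol adduct (imide carbonyl = C5; 6-OMe; 7-OH; 6R,7S)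
Conditions: 16, Bu2BOTf, Et3N, CH2Cl2, −78 to 0 °C; then 14, −78 to 0 °C; pH 7 buffer, MeOH, H2O2
Reagents that add atoms: none
Why: Evans syn-glycolate aldol, in which the (Z)-boron enolate reacts through a chair transition state on the face opposite the benzyl group, so that the (R)-auxiliary should set C6 and C7 syn (C6 R in the imide, which becomes S once C5 is an alkyne carbon, and C7 S).

Step 14
Reactants: 17 syn-aldol adduct
Product: 18 C7 tert-butyldimethylsilyl ether of 17
Conditions: TBSOTf, 2,6-lutidine, CH2Cl2, −78 to 0 °C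
Reagents that add atoms: tert-butyldimethylsilyl trifluoromethanesulfonate, CC(C)(C)[Si](C)(C)OS(=O)(=O)C(F)(F)F
Why: Silylation of the hindered allylic alcohol with the silyl triflate and a non-nucleophilic base, which does not provoke retro-aldol cleavage.

Step 15
Reactants: 18 silylated imide
Product: 19 C5 primary alcohol (6S,7S)
Conditions: LiBH4, MeOH (1.5 equiv), THF, 0 °C
Reagents that add atoms: none
Why: Reductive cleavage of the N-acyloxazolidinone by LiBH4 should give the primary alcohol and return the auxiliary, the nitroarene, acetonide and silyl ether being inert at 0 °C.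

Step 16
Reactants: 19 C5 primary alcohol
Product: 20 C5 aldehyde (6R,7S)
Conditions: Dess–Martin periodinane, CH2Cl2, 0 °C to rt
Reagents that add atoms: none
Why: Dess–Martin oxidation under near-neutral conditions, which should not epimerize the α-methoxy aldehyde.

Step 17
Reactants: 20 C5 aldehyde
Product: 21 terminal alkyne (C4≡C5; 6S,7S)
Conditions: MeC(O)C(N2)P(O)(OMe)2, K2CO3, MeOH, 0 °C to rt
Reagents that add atoms: dimethyl (1-diazo-2-oxopropyl)phosphonate, CC(=O)C(=[N+]=[N-])P(=O)(OC)OC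
Why: Seyferth–Gilbert homologation with the Ohira–Bestmann reagent, in which the diazomethylphosphonate anion adds to the aldehyde and loss of phosphate and N2 with 1,2-hydride shift of the alkylidene carbene should give the alkyne under conditions mild enough for the nitroarene.

Step 18
Reactants: 21 terminal alkyne
Product: 22 methyl-capped alkyne (C5 propynyl)
Conditions: LiN(SiMe3)2, THF, −78 °C; MeOTf, −78 to −20 °C
Reagents that add atoms: methyl trifluoromethanesulfonate, COS(=O)(=O)C(F)(F)F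
Why: Deprotonation of the alkyne C–H with a non-nucleophilic amide base and SN2 methylation of the acetylide at low temperature should install the methyl cap that alkyne metathesis requires.

Step 19
Reactants: 22 methyl-capped alkyne (nitroarene)
Product: 23 aniline (3-amino-2,5-dimethoxyphenyl at C15)
Conditions: Fe powder, NH4Cl, EtOH/H2O (4:1), 70 °C
Reagents that add atoms: none
Why: Béchamp-type electron-transfer reduction, which should convert the nitroarene into the aniline and leave the alkyne, alkene, silyl ether and acetonide untouched.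

Step 20
Reactants: 24 but-2-yn-1-ol; 25 ethyl 2-(triphenylphosphoranylidene)propanoate
Product: 27 ethyl (E)-2-methylhex-2-en-4-ynoate, via but-2-ynal 26 (not isolated)
Conditions: MnO2 (10 equiv), CH2Cl2, rt
Reagents that add atoms: none
Why: Tandem oxidation–Wittig olefination, in which MnO2 oxidizes the propargylic alcohol to the volatile ynal and the stabilized ylide traps it at once to give the E-configured 2-methyl enoate.

Step 21
Reactants: 27 ethyl (E)-2-methylhex-2-en-4-ynoate
Product: 28 (E)-2-methylhex-2-en-4-ynoic acid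
Conditions: LiOH, THF/H2O, rt; then 1 M HCl
Reagents that add atoms: lithium hydroxide, [Li+].[OH-]
Why: Saponification by acyl–oxygen cleavage, with no stereocentre or base-labile group in the substrate.

Step 22
Reactants: 23 aniline; 28 (E)-2-methylhex-2-en-4-ynoic acid
Product: 30 anilide diyne (metathesis precursor), via acid chloride 29 (not isolated)
Conditions: 28, (COCl)2, DMF (cat.), CH2Cl2, 0 °C to rt, evaporate; then 23, pyridine, CH2Cl2, 0 °C to rt
Reagents that add atoms: none
Why: Acid chloride formation under Vilsmeier catalysis followed by N-acylation of the moderately nucleophilic aniline, the only N–H or O–H nucleophile in 23.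

Step 23
Reactants: 30 anilide diyne
Product: 31 macrocyclic (2E)-en-4-yne lactam
Conditions: Mo(≡CC6H4-4-OMe)(OSiPh3)3 (20 mol%), 5 Å molecular sieves, toluene (2 mM), 80 °C
Reagents that add atoms: none
Why: The Mo≡C unit of the catalyst and one C≡C–CH3 unit combine by (2+2) cycloaddition to a molybdacyclobutadiene, which opens the other way to expel but-2-yne and leave a substrate-bound alkylidyne, and the same two events at the second alkyne form the C4≡C5 bond and return the catalyst. The closest known reaction type is ring-closing alkyne metathesis of a methyl-capped 1,3-enyne with a propargylic ether by triphenylsilanolate molybdenum alkylidynes, as used for macrocyclic E,Z-dienes after semireduction. The one ring closed is the 19-membered lactam ring, formed end to end from the acyclic α,ω-diyne at high dilution, and no stereocentre is created, so C6 and C7 beside the reacting alkyne keep their configuration. The step needs alkyne-over-alkene chemoselectivity and ring closure over oligomerization: the alkylidyne does not engage the E-C2 and E-C8 alkenes, the 5 Å sieves trap but-2-yne and make closure irreversible, and the anilide, the arene, the dioxolane and the two alkenes restrict the freedom of the chain. The ethers, silyl ether and acetal are inert, and amide N–H groups are tolerated by this catalyst class, so the secondary anilide should not stop turnover.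

Step 24
Reactants: 31 macrocyclic (2E)-en-4-yne lactam
Product: 32 macrocyclic (2E,4Z)-dienamide (7-OTBS)
Conditions: H2 (1 atm), Pd/CaCO3 poisoned with Pb(OAc)2, quinoline, EtOAc, rt
Reagents that add atoms: none
Why: Lindlar semihydrogenation, in which syn delivery of H2 on the poisoned palladium surface should convert the ring alkyne into the 4Z alkene while the trisubstituted C8 alkene stays intact.

Step 25
Reactants: 32 macrocyclic (2E,4Z)-dienamide (7-OTBS)
Product: 33 C7 alcohol
Conditions: Bu4NF, THF, 0 °C to rt; aq. NH4Cl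
Reagents that add atoms: none
Why: Fluoride-induced Si–O cleavage, driven by the strong Si–F bond, should free the allylic C7 hydroxyl without affecting the acetonide or the methyl ethers.

Step 26
Reactants: 33 C7 alcohol
Product: 35 C7 carbamate, via trichloroacetyl carbamate 34 (not isolated)
Conditions: Cl3CC(O)NCO, CH2Cl2, 0 °C; then K2CO3 (0.2 equiv), MeOH, rt
Reagents that add atoms: trichloroacetyl isocyanate, O=C=NC(=O)C(Cl)(Cl)Cl
Why: Carbamoylation by addition of the alcohol to the activated isocyanate, followed by mild methanolysis of the trichloroacetyl group to leave the primary carbamate on O7, the only free hydroxyl.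

Step 27
Reactants: 35 C7 carbamate (dimethoxyarene)
Product: 36 quinone (C18 and C21 carbonyls; acetonide intact)
Conditions: (NH4)2Ce(NO3)6, MeCN/H2O (2:1), 0 °C
Reagents that add atoms: water, O
Why: Oxidative demethylation of the 2-amido-1,4-dimethoxyarene by two single-electron oxidations with attack of water at C18 and C21 and loss of two methanol, the usual final oxidation of benzoquinone ansamycins, run briefly at 0 °C so that the acetonide keeps the diol away from the oxidant.

Step 28
Reactants: 36 quinone acetonide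
Product: 38 target CNP0523404.1, via quinone diol 37 (not isolated)
Conditions: 1 M HCl, THF, rt; then Na2S2O4, H2O/EtOAc, rt, argon
Reagents that add atoms: none
Why: Acid-catalysed acetal hydrolysis should free the 11,12-diol and dithionite then reduces the quinone to the hydroquinone by two-electron transfer, done last and under argon because the hydroquinone is air-sensitive.

**Compound list**

1 | 2-hydroxy-5-methoxy-3-nitrobenzaldehyde | O=Cc1cc(OC)cc([N+](=O)[O-])c1O | starting material
2 | 2,5-dimethoxy-3-nitrobenzaldehyde | O=[N+]([O-])c1cc(OC)cc(C=O)c1OC | intermediate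
3 | (1R,2S)-1-(2,5-dimethoxy-3-nitrophenyl)-2-methylbut-3-en-1-ol | O=[N+]([O-])c1cc(OC)cc(c1OC)[C@H](O)[C@@H](C)C=C | intermediate
4 | 2,5-dimethoxy-1-[(1R,2S)-1-methoxy-2-methylbut-3-en-1-yl]-3-nitrobenzene | O=[N+]([O-])c1cc(OC)cc(c1OC)[C@H](OC)[C@@H](C)C=C | intermediate
5 | (4S,5R)-5-(2,5-dimethoxy-3-nitrophenyl)-5-methoxy-4-methylpentanal | O=[N+]([O-])c1cc(OC)cc(c1OC)[C@H](OC)[C@@H](C)CCC=O | intermediate
6 | (2S,4S,5R)-2-(anilinooxy)-5-(2,5-dimethoxy-3-nitrophenyl)-5-methoxy-4-methylpentanal | O=[N+]([O-])c1cc(OC)cc(c1OC)[C@H](OC)[C@@H](C)C[C@H](ONc2ccccc2)C=O | intermediate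
7 | (2S,4S,5R)-2-(anilinooxy)-5-(2,5-dimethoxy-3-nitrophenyl)-5-methoxy-4-methylpentan-1-ol | O=[N+]([O-])c1cc(OC)cc(c1OC)[C@H](OC)[C@@H](C)C[C@H](ONc2ccccc2)CO | intermediate
8 | (2S,4S,5R)-5-(2,5-dimethoxy-3-nitrophenyl)-5-methoxy-4-methylpentane-1,2-diol | O=[N+]([O-])c1cc(OC)cc(c1OC)[C@H](OC)[C@@H](C)C[C@H](O)CO | intermediate
9 | 2,5-dimethoxy-1-[(1R,2S,4S)-1-methoxy-2-methyl-4,5-bis(triethylsilyloxy)pentyl]-3-nitrobenzene | O=[N+]([O-])c1cc(OC)cc(c1OC)[C@H](OC)[C@@H](C)C[C@H](O[Si](CC)(CC)CC)CO[Si](CC)(CC)CC | intermediate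
10 | (2S,4S,5R)-5-(2,5-dimethoxy-3-nitrophenyl)-5-methoxy-4-methyl-2-(triethylsilyloxy)pentanal | O=[N+]([O-])c1cc(OC)cc(c1OC)[C@H](OC)[C@@H](C)C[C@H](O[Si](CC)(CC)CC)C=O | intermediate
11 | (3S,4R,5S,7S,8R)-8-(2,5-dimethoxy-3-nitrophenyl)-8-methoxy-3,7-dimethyl-5-(triethylsilyloxy)oct-1-en-4-ol | O=[N+]([O-])c1cc(OC)cc(c1OC)[C@H](OC)[C@@H](C)C[C@H](O[Si](CC)(CC)CC)[C@H](O)[C@@H](C)C=C | intermediate
12 | (3S,4R,5S,7S,8R)-8-(2,5-dimethoxy-3-nitrophenyl)-8-methoxy-3,7-dimethyloct-1-ene-4,5-diol | O=[N+]([O-])c1cc(OC)cc(c1OC)[C@H](OC)[C@@H](C)C[C@H](O)[C@H](O)[C@@H](C)C=C | intermediate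
13 | (4R,5S)-4-[(2S)-but-3-en-2-yl]-5-[(2S,3R)-3-(2,5-dimethoxy-3-nitrophenyl)-3-methoxy-2-methylpropyl]-2,2-dimethyl-1,3-dioxolane | O=[N+]([O-])c1cc(OC)cc(c1OC)[C@H](OC)[C@@H](C)C[C@@H]2OC(C)(C)O[C@@H]2[C@@H](C)C=C | intermediate
14 | (2E,4S)-4-{(4R,5S)-5-[(2S,3R)-3-(2,5-dimethoxy-3-nitrophenyl)-3-methoxy-2-methylpropyl]-2,2-dimethyl-1,3-dioxolan-4-yl}-2-methylpent-2-enal | O=[N+]([O-])c1cc(OC)cc(c1OC)[C@H](OC)[C@@H](C)C[C@@H]2OC(C)(C)O[C@@H]2[C@@H](C)/C=C(\C)C=O | intermediate
15 | (R)-4-benzyloxazolidin-2-one | O=C1OC[C@@H](Cc2ccccc2)N1 | starting material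
16 | (R)-4-benzyl-3-(2-methoxyacetyl)oxazolidin-2-one | O=C1OC[C@@H](Cc2ccccc2)N1C(=O)COC | intermediate
17 | syn-aldol adduct: N-acyl (4R)-4-benzyloxazolidin-2-one whose acyl group is the C5–C15 chain (C5 imide carbonyl) with 6-OMe, 7-OH, (8E)-8-Me, 10-Me, 11,12-O-isopropylidene, 14-Me, 15-OMe and 15-(2,5-dimethoxy-3-nitrophenyl); (6R,7S,10S,11R,12S,14S,15R) | O=[N+]([O-])c1cc(OC)cc(c1OC)[C@H](OC)[C@@H](C)C[C@@H]2OC(C)(C)O[C@@H]2[C@@H](C)/C=C(\C)[C@H](O)[C@@H](OC)C(=O)N3C(=O)OC[C@H]3Cc4ccccc4 | intermediate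
18 | 7-O-tert-butyldimethylsilyl ether of 17; (6R,7S,10S,11R,12S,14S,15R) | O=[N+]([O-])c1cc(OC)cc(c1OC)[C@H](OC)[C@@H](C)C[C@@H]2OC(C)(C)O[C@@H]2[C@@H](C)/C=C(\C)[C@H](O[Si](C)(C)C(C)(C)C)[C@@H](OC)C(=O)N3C(=O)OC[C@H]3Cc4ccccc4 | intermediate
19 | C5 primary alcohol of the C5–C15 chain (5-OH, 6-OMe, 7-OTBS, other groups as in 18); (6S,7S,10S,11R,12S,14S,15R) | O=[N+]([O-])c1cc(OC)cc(c1OC)[C@H](OC)[C@@H](C)C[C@@H]2OC(C)(C)O[C@@H]2[C@@H](C)/C=C(\C)[C@H](O[Si](C)(C)C(C)(C)C)[C@@H](OC)CO | intermediate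
20 | C5 aldehyde of the C5–C15 chain (6-OMe, 7-OTBS); (6R,7S,10S,11R,12S,14S,15R) | O=[N+]([O-])c1cc(OC)cc(c1OC)[C@H](OC)[C@@H](C)C[C@@H]2OC(C)(C)O[C@@H]2[C@@H](C)/C=C(\C)[C@H](O[Si](C)(C)C(C)(C)C)[C@@H](OC)C=O | intermediate
21 | terminal alkyne C4≡C5 on the C4–C15 chain (6-OMe, 7-OTBS, (8E)-8-Me, 10-Me, 11,12-O-isopropylidene, 14-Me, 15-OMe, 15-(2,5-dimethoxy-3-nitrophenyl)); (6S,7S,10S,11R,12S,14S,15R) | O=[N+]([O-])c1cc(OC)cc(c1OC)[C@H](OC)[C@@H](C)C[C@@H]2OC(C)(C)O[C@@H]2[C@@H](C)/C=C(\C)[C@H](O[Si](C)(C)C(C)(C)C)[C@@H](OC)C#C | intermediate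
22 | methyl-capped alkyne: 21 with CH3 on C4; (6S,7S,10S,11R,12S,14S,15R) | O=[N+]([O-])c1cc(OC)cc(c1OC)[C@H](OC)[C@@H](C)C[C@@H]2OC(C)(C)O[C@@H]2[C@@H](C)/C=C(\C)[C@H](O[Si](C)(C)C(C)(C)C)[C@@H](OC)C#CC | intermediate
23 | aniline: 22 with the nitro group reduced to NH2 (3-amino-2,5-dimethoxyphenyl on C15) | Nc1cc(OC)cc(c1OC)[C@H](OC)[C@@H](C)C[C@@H]2OC(C)(C)O[C@@H]2[C@@H](C)/C=C(\C)[C@H](O[Si](C)(C)C(C)(C)C)[C@@H](OC)C#CC | intermediate
24 | but-2-yn-1-ol | CC#CCO | starting material
25 | ethyl 2-(triphenylphosphoranylidene)propanoate | CCOC(=O)C(C)=P(c1ccccc1)(c1ccccc1)c1ccccc1 | starting material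
26 | but-2-ynal | CC#CC=O | intermediate
27 | ethyl (E)-2-methylhex-2-en-4-ynoate | CC#C/C=C(\C)C(=O)OCC | intermediate
28 | (E)-2-methylhex-2-en-4-ynoic acid | CC#C/C=C(\C)C(=O)O | intermediate
29 | (E)-2-methylhex-2-en-4-ynoyl chloride | CC#C/C=C(\C)C(=O)Cl | intermediate
30 | anilide diyne: N-[(E)-2-methylhex-2-en-4-ynoyl] derivative of 23 (7-OTBS, 11,12-acetonide, arene dimethyl ether); (2E,8E,6S,7S,10S,11R,12S,14S,15R) | CC#C/C=C(\C)C(=O)Nc1cc(OC)cc(c1OC)[C@H](OC)[C@@H](C)C[C@@H]2OC(C)(C)O[C@@H]2[C@@H](C)/C=C(\C)[C@H](O[Si](C)(C)C(C)(C)C)[C@@H](OC)C#CC | intermediate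
31 | 19-membered (2E)-en-4-yne lactam (C4≡C5 in the ring; 7-OTBS, 11,12-acetonide, arene dimethyl ether); (2E,8E,6S,7S,10S,11R,12S,14S,15R) | CO[C@H]1C#C/C=C(\C)C(=O)Nc2cc(OC)cc(c2OC)[C@H](OC)[C@@H](C)C[C@@H]3OC(C)(C)O[C@@H]3[C@@H](C)/C=C(\C)[C@@H]1O[Si](C)(C)C(C)(C)C | intermediate
32 | 19-membered (2E,4Z,8E)-lactam, 7-OTBS, 11,12-acetonide, arene dimethyl ether | CO[C@H]1/C=C\C=C(/C)C(=O)Nc2cc(OC)cc(c2OC)[C@H](OC)[C@@H](C)C[C@@H]3OC(C)(C)O[C@@H]3[C@@H](C)/C=C(\C)[C@@H]1O[Si](C)(C)C(C)(C)C | intermediate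
33 | 32 with free 7-OH | CO[C@H]1/C=C\C=C(/C)C(=O)Nc2cc(OC)cc(c2OC)[C@H](OC)[C@@H](C)C[C@@H]3OC(C)(C)O[C@@H]3[C@@H](C)/C=C(\C)[C@@H]1O | intermediate
34 | 7-O-[N-(trichloroacetyl)carbamoyl] derivative of 33 | CO[C@H]1/C=C\C=C(/C)C(=O)Nc2cc(OC)cc(c2OC)[C@H](OC)[C@@H](C)C[C@@H]3OC(C)(C)O[C@@H]3[C@@H](C)/C=C(\C)[C@@H]1OC(=O)NC(=O)C(Cl)(Cl)Cl | intermediate
35 | 7-O-carbamate of 33 (11,12-acetonide, arene dimethyl ether) | CO[C@H]1/C=C\C=C(/C)C(=O)Nc2cc(OC)cc(c2OC)[C@H](OC)[C@@H](C)C[C@@H]3OC(C)(C)O[C@@H]3[C@@H](C)/C=C(\C)[C@@H]1OC(N)=O | intermediate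
36 | quinone of 35 (C18 and C21 carbonyls), 11,12-acetonide | CO[C@H]1/C=C\C=C(/C)C(=O)NC2=CC(=O)C=C(C2=O)[C@H](OC)[C@@H](C)C[C@@H]3OC(C)(C)O[C@@H]3[C@@H](C)/C=C(\C)[C@@H]1OC(N)=O | intermediate
37 | quinone with free 11,12-diol | CO[C@H]1/C=C\C=C(/C)C(=O)NC2=CC(=O)C=C(C2=O)[C@H](OC)[C@@H](C)C[C@H](O)[C@H](O)[C@@H](C)/C=C(\C)[C@@H]1OC(N)=O | intermediate
38 | CNP0523404.1: 19-membered (2E,4Z,8E)-lactam, 18,21-hydroquinone, 6-OMe, 7-OCONH2, 11,12-diol, 15-OMe; (6S,7S,10S,11R,12S,14S,15R) | CO[C@H]1/C=C\C=C(/C)C(=O)Nc2cc(O)cc(c2O)[C@H](OC)[C@@H](C)C[C@H](O)[C@H](O)[C@@H](C)/C=C(\C)[C@@H]1OC(N)=O | target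

**Totals.** Total step count: 28. Longest linear sequence: 25 steps (steps 1–11, 13–19 and 22–28, from compound 1 to compound 38).

**Steps most likely to fail and their fallbacks**

Step 23 (ring-closing alkyne metathesis). What may go wrong: slow turnover of the alkylidyne in the presence of the anilide N–H, or oligomerization in place of ring closure. Fallback: the C4–C5 bond is made first and the ring is closed at the amide. The fallback sets out from terminal alkyne 21. Sonogashira coupling with ethyl (E)-3-iodo-2-methylprop-2-enoate (Pd(PPh3)2Cl2, CuI, Et3N, THF, rt) should give the nitro enyne ester F1. Saponification (LiOH, THF/MeOH/H2O) should give the nitro enyne acid F2, and Fe/NH4Cl reduction the amino enyne acid F3. Macrolactamization (BOP-Cl, iPr2NEt, toluene, high dilution, 85 °C) then comes back to the route at macrocycle 31.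

Step 18 (alkyne methylation). What may go wrong: electron transfer or addition between the amide base or the acetylide and the nitroarene, which would consume the substrate before methylation. Fallback: the polarity is reversed. Starting from 21, bromination of the alkyne terminus (NBS, AgNO3 cat., acetone, rt) should give the bromoalkyne F4. Negishi coupling with MeZnCl (Pd(PPh3)4, THF, rt) comes back to the route at 22.

Step 11 (cross-metathesis with methacrolein). What may go wrong: low conversion because of the allylic branch at C10, with homodimerization of the terminal alkene. Fallback: starting from 13, ozonolysis (O3, CH2Cl2/MeOH, −78 °C; PPh3) should give the C9 aldehyde F5. Wittig olefination with 2-(triphenylphosphoranylidene)propanal (toluene, 90 °C) comes back to the route at enal 14.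

**Further compounds**

F1 | step 23 | nitro enyne ethyl ester: ethyl ester of the C1–C15 seco acid with the (2E)-2-methyl-2-en-4-yne unit, 6-OMe, 7-OTBS, (8E), 11,12-acetonide, 15-OMe and 15-(2,5-dimethoxy-3-nitrophenyl) | O=[N+]([O-])c1cc(OC)cc(c1OC)[C@H](OC)[C@@H](C)C[C@@H]2OC(C)(C)O[C@@H]2[C@@H](C)/C=C(\C)[C@H](O[Si](C)(C)C(C)(C)C)[C@@H](OC)C#C/C=C(\C)C(=O)OCC
F2 | step 23 | nitro enyne acid (free C1 acid of F1) | O=[N+]([O-])c1cc(OC)cc(c1OC)[C@H](OC)[C@@H](C)C[C@@H]2OC(C)(C)O[C@@H]2[C@@H](C)/C=C(\C)[C@H](O[Si](C)(C)C(C)(C)C)[C@@H](OC)C#C/C=C(\C)C(=O)O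
F3 | step 23 | amino enyne acid (seco acid with 3-amino-2,5-dimethoxyphenyl on C15) | Nc1cc(OC)cc(c1OC)[C@H](OC)[C@@H](C)C[C@@H]2OC(C)(C)O[C@@H]2[C@@H](C)/C=C(\C)[C@H](O[Si](C)(C)C(C)(C)C)[C@@H](OC)C#C/C=C(\C)C(=O)O
F4 | step 18 | bromoalkyne: 21 with Br on C4 | O=[N+]([O-])c1cc(OC)cc(c1OC)[C@H](OC)[C@@H](C)C[C@@H]2OC(C)(C)O[C@@H]2[C@@H](C)/C=C(\C)[C@H](O[Si](C)(C)C(C)(C)C)[C@@H](OC)C#CBr
F5 | step 11 | C9 aldehyde: (2R)-2-{(4R,5S)-5-[(2S,3R)-3-(2,5-dimethoxy-3-nitrophenyl)-3-methoxy-2-methylpropyl]-2,2-dimethyl-1,3-dioxolan-4-yl}propanal | O=[N+]([O-])c1cc(OC)cc(c1OC)[C@H](OC)[C@@H](C)C[C@@H]2OC(C)(C)O[C@@H]2[C@@H](C)C=O
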